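**Retrosynthetic overview**

- C2 is a hemiketal carbon that equilibrates with the open 1-aryl-1,2-dione, so the (2R) target is taken from its racemate at the very end by crystallising one diastereomeric amine salt while C2 epimerises.
- The furanone ring (O1–C2–C3–C3a–C7a) is the only ring formed and closes last: unmasking a 2-acyl-1,3-dithiane frees the C2 ketone and the C7a phenol adds to it.
- The strategy rests on O1 (on C7a) and the ketone carbon C3 (on C3a) being neighbouring substituents of the resorcinol ring. Both bonds, O1–C7a and C3–C3a, are made at once by inserting the C7a≡C3a aryne into the C–O bond of a carboxylate, with a removable bromine at C4 steering oxygen to C7a.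
- The o-silylaryl triflate comes from hydroquinone. The acid comes from ethyl 1,3-dithiane-2-carboxylate and (2E,6E)-farnesyl bromide, the dithiane masking the 2-oxo group.

Key step: step 7

Assumption: the (2R) centre is configurationally labile in solution through ring–chain tautomerism, so it is fixed only in the last two steps and the free compound is kept cold and free of base; the amine is whichever pseudo-enantiomer, quinine or quinidine, gives the (2R) salt as the less soluble diastereomer.

Throughout, farnesyl = (2E,6E)-3,7,11-trimethyldodeca-2,6,10-trien-1-yl.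

**Route**

Step 1
Reactants: 1 hydroquinone
Product: 2 4-(methoxymethoxy)phenol
Conditions: 1 (3 equiv), NaH (1.0 equiv), DMF, 0 °C; MOMCl (1.0 equiv), 0 °C → rt
Reagents that add atoms: chloromethyl methyl ether, COCCl
Why: Williamson etherification of the mono-phenoxide, in which the excess of the symmetrical diol keeps double alkylation low and leftover hydroquinone is washed out with water.

Step 2
Reactants: 2 4-(methoxymethoxy)phenol
Product: 3 2,6-dibromo-4-(methoxymethoxy)phenol
Conditions: NBS (2.05 equiv), i-Pr2NH (0.1 equiv), CH2Cl2, 0 °C → rt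
Reagents that add atoms: N-bromosuccinimide, O=C1CCC(=O)N1Br
Why: Amine-catalysed electrophilic bromination goes ortho to the free hydroxyl (the stronger activator, both ortho positions equivalent), and the non-acidic medium leaves the MOM acetal intact.

Step 3
Reactants: 3 2,6-dibromo-4-(methoxymethoxy)phenol
Product: 4 [2,6-dibromo-4-(methoxymethoxy)phenoxy]trimethylsilane
Conditions: HMDS (1.5 equiv), THF, 65 °C; volatiles removed in vacuo
Reagents that add atoms: hexamethyldisilazane, C[Si](C)(C)N[Si](C)(C)C
Why: O-silylation with hexamethyldisilazane gives the aryl silyl ether needed for the silyl migration and releases only ammonia.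

Step 4
Reactants: 4 [2,6-dibromo-4-(methoxymethoxy)phenoxy]trimethylsilane
Product: 7 2-bromo-4-(methoxymethoxy)-6-(trimethylsilyl)phenyl trifluoromethanesulfonate, via aryllithium 5 (not isolated), via lithium phenoxide 6 (not isolated)
Conditions: n-BuLi (1.05 equiv), THF, −78 °C, 30 min; Tf2O (1.2 equiv), −78 °C → 0 °C
Reagents that add atoms: trifluoromethanesulfonic anhydride, O=S(=O)(OS(=O)(=O)C(F)(F)F)C(F)(F)F
Why: Bromine–lithium exchange at one of the two equivalent bromines gives an aryllithium ortho to the silyloxy group, retro-Brook 1,3-migration moves silicon from oxygen to carbon, and the phenoxide is trapped as the triflate (the standard route to o-silylaryl triflates).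

Step 5
Reactants: 8 ethyl 1,3-dithiane-2-carboxylate; 9 (2E,6E)-farnesyl bromide
Product: 10 ethyl 2-farnesyl-1,3-dithiane-2-carboxylate
Conditions: NaH (1.1 equiv), toluene–DMF (4:1), 0 °C; then 9 (1.0 equiv), 0 °C → rt
Reagents that add atoms: none
Why: The ester- and sulfur-stabilised carbanion is soft and alkylates the primary allylic bromide by SN2 at C1 without allylic transposition, so the 2E,6E geometry is kept.

Step 6
Reactants: 10 ethyl 2-farnesyl-1,3-dithiane-2-carboxylate
Product: 11 2-farnesyl-1,3-dithiane-2-carboxylic acid
Conditions: KOH (4 equiv), EtOH–H2O (4:1), 70 °C; then 1 M HCl to pH 3, 0 °C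
Reagents that add atoms: potassium hydroxide, [K+].[OH-]
Why: Saponification of the ethyl ester, in which the fully substituted α-carbon cannot enolise or eliminate and cold mild acidification spares the alkenes.

Step 7
Reactants: 11 2-farnesyl-1,3-dithiane-2-carboxylic acid; 7 2-bromo-4-(methoxymethoxy)-6-(trimethylsilyl)phenyl trifluoromethanesulfonate
Product: 14 [2-bromo-6-hydroxy-4-(methoxymethoxy)phenyl](2-farnesyl-1,3-dithian-2-yl)methanone, via cesium carboxylate 12 (not isolated), via aryne 13 (not isolated)
Conditions: 11 (1.0 equiv), Cs2CO3 (0.5 equiv), MeOH, rt, then evaporated and dried (toluene azeotrope); 7 (1.4 equiv), CsF (3 equiv), THF, 110 °C, sealed tube; cold 0.5 M HCl work-up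
Reagents that add atoms: none
Why: Fluoride removes the trimethylsilyl group of 7 and triflate departs to give aryne 13; the carboxylate oxygen of 12 adds to the aryne carbon that becomes C7a, and the aryl anion left at C3a attacks the carbonyl of the aryl ester just formed through a four-membered alkoxide, which opens to the cesium o-acylphenoxide (net insertion of the aryne into the C–O bond of the acid). The closest known reaction is the fluoride-induced C–O insertion of arynes from o-silylaryl triflates into carboxylic acids, which gives o-hydroxyaryl ketones; the acid is used here as its dry cesium salt so that no acidic proton can quench the aryl anion to the plain aryl ester. No ring is closed and no stereocentre is formed in this step. The selectivity needed is regiochemical: the bromine next to the triple bond withdraws inductively, so the nucleophile attacks the remote aryne carbon (C7a) and the negative charge develops beside bromine (C3a), whereas the C6 oxygen, one carbon further away, has only a weak influence. Chemoselectively, the anionic oxygen should add faster than the neutral dithiane sulfur or the chain alkenes (ene reaction), the intramolecular acyl shift should outrun loss of bromide from the 2-bromoaryl anion, and the fully substituted dithiane carbon rules out ketene or enolate pathways.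

Step 8
Reactants: 14 [2-bromo-6-hydroxy-4-(methoxymethoxy)phenyl](2-farnesyl-1,3-dithian-2-yl)methanone
Product: 16 [2-hydroxy-4-(methoxymethoxy)phenyl](2-farnesyl-1,3-dithian-2-yl)methanone, via dilithio species 15 (not isolated)
Conditions: t-BuLi (3.1 equiv), THF, −78 °C, 15 min; AcOH, −78 °C → rt
Reagents that add atoms: none
Why: Halogen–lithium exchange followed by protonation should be faster than addition to the ketone (flanked by a 2,6-disubstituted arene and a quaternary carbon, and deactivated by the ortho phenoxide), and it is preferred to a palladium-catalysed formate reduction because an arylpalladium at C4 would lie within reach of the first chain alkene for a 6-exo Heck cyclisation.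

Step 9
Reactants: 16 [2-hydroxy-4-(methoxymethoxy)phenyl](2-farnesyl-1,3-dithian-2-yl)methanone
Product: 17 (2,4-dihydroxyphenyl)(2-farnesyl-1,3-dithian-2-yl)methanone
Conditions: 3 M aq. HCl–MeOH (1:10), 40 °C
Reagents that add atoms: none
Why: Acid-catalysed transacetalisation to methanol cleaves the aryl MOM ether while the dithiane, inert to acid, keeps the 2-oxo group masked, so no hemiketal or methyl ketal can form and the dilute acid leaves the trisubstituted alkenes alone.

Step 10
Reactants: 17 (2,4-dihydroxyphenyl)(2-farnesyl-1,3-dithian-2-yl)methanone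
Product: 19 racemic 2-farnesyl-2,6-dihydroxy-1-benzofuran-3(2H)-one, via open diketone 18 (not isolated)
Conditions: MeI (15 equiv), CaCO3 (3 equiv), MeCN–H2O (4:1), 40 °C, dark
Reagents that add atoms: water, O
Why: Alkylative dithiane hydrolysis (S-methylation, thionium ion, water) frees the 1,2-diketone, whose C2 ketone is captured by the ortho phenol (5-exo-trig) to give the favoured cyclic hemiketal as a racemate, the near-neutral carbonate buffer keeping phenols protonated and alkenes untouched.

Step 11
Reactants: 19 racemic 2-farnesyl-2,6-dihydroxy-1-benzofuran-3(2H)-one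
Product: 20 quininium or quinidinium (2R)-2-farnesyl-2-hydroxy-3-oxo-2,3-dihydro-1-benzofuran-6-olate (1:1 salt)
Conditions: quinine or quinidine (1.0 equiv, whichever furnishes the 2R salt), MeCN, 45 °C → 20 °C with seeding, slurry aged 24–48 h; filtration
Reagents that add atoms: quinine or quinidine, COc1ccc2nccc(C(O)C3CC4CCN3CC4C=C)c2c1
Why: Proposed new method: the acidic C6 phenol (para to the ketone) forms diastereomeric salts, the tertiary amine catalyses opening of the hemiketal to achiral diketone 18 and reclosure so that C2 epimerises in solution, and crystallisation of the less soluble salt drains this equilibrium, the crystal lattice of the alkaloid salt being the element that sets (2R); the closest known reaction type is the crystallisation-induced diastereomer transformation of chiral-amine salts of acids carrying a labile stereocentre, together with the known ready racemisation of 2-hydroxybenzofuran-3-ones by ring opening.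

Step 12
Reactants: 20 quininium or quinidinium (2R)-2-farnesyl-2-hydroxy-3-oxo-2,3-dihydro-1-benzofuran-6-olate
Product: 21 (2R)-2,6-dihydroxy-2-[(2E,6E)-3,7,11-trimethyldodeca-2,6,10-trien-1-yl]-1-benzofuran-3(2H)-one
Conditions: MTBE / 0.2 M aq. HCl, 0 °C, brief; organic layer dried (Na2SO4) and evaporated below 20 °C
Reagents that add atoms: none
Why: Cold acid–base partition protonates the phenolate and carries the alkaloid into water, and ring opening of the hemiketal should be slow at 0 °C in the absence of base, so the configuration fixed in the crystal is carried into the free compound.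

**Compound list**

1 | hydroquinone | Oc1ccc(O)cc1 | starting material
2 | 4-(methoxymethoxy)phenol | COCOc1ccc(O)cc1 | intermediate
3 | 2,6-dibromo-4-(methoxymethoxy)phenol | COCOc1cc(Br)c(O)c(Br)c1 | intermediate
4 | [2,6-dibromo-4-(methoxymethoxy)phenoxy]trimethylsilane | COCOc1cc(Br)c(O[Si](C)(C)C)c(Br)c1 | intermediate
5 | [3-bromo-5-(methoxymethoxy)-2-(trimethylsilyloxy)phenyl]lithium | COCOc1cc(Br)c(O[Si](C)(C)C)c([Li])c1 | intermediate (not isolated)
6 | lithium 2-bromo-4-(methoxymethoxy)-6-(trimethylsilyl)phenoxide | COCOc1cc(Br)c([O-])c([Si](C)(C)C)c1.[Li+] | intermediate (not isolated)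
7 | 2-bromo-4-(methoxymethoxy)-6-(trimethylsilyl)phenyl trifluoromethanesulfonate | COCOc1cc(Br)c(OS(=O)(=O)C(F)(F)F)c([Si](C)(C)C)c1 | intermediate
8 | ethyl 1,3-dithiane-2-carboxylate | CCOC(=O)C1SCCCS1 | starting material
9 | (2E,6E)-farnesyl bromide | CC(C)=CCC/C(C)=C/CC/C(C)=C/CBr | starting material
10 | ethyl 2-farnesyl-1,3-dithiane-2-carboxylate | CC(C)=CCC/C(C)=C/CC/C(C)=C/CC1(SCCCS1)C(=O)OCC | intermediate
11 | 2-farnesyl-1,3-dithiane-2-carboxylic acid | CC(C)=CCC/C(C)=C/CC/C(C)=C/CC1(SCCCS1)C(=O)O | intermediate
12 | cesium 2-farnesyl-1,3-dithiane-2-carboxylate | CC(C)=CCC/C(C)=C/CC/C(C)=C/CC1(SCCCS1)C(=O)[O-].[Cs+] | intermediate (not isolated)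
13 | 3-bromo-5-(methoxymethoxy)benzyne | COCOC1=CC#CC(Br)=C1 | intermediate (not isolated)
14 | [2-bromo-6-hydroxy-4-(methoxymethoxy)phenyl](2-farnesyl-1,3-dithian-2-yl)methanone | CC(C)=CCC/C(C)=C/CC/C(C)=C/CC1(SCCCS1)C(=O)c1c(O)cc(OCOC)cc1Br | intermediate
15 | dilithio species: lithium 3-lithio-2-[(2-farnesyl-1,3-dithian-2-yl)carbonyl]-5-(methoxymethoxy)phenoxide | CC(C)=CCC/C(C)=C/CC/C(C)=C/CC1(SCCCS1)C(=O)c1c([Li])cc(OCOC)cc1O[Li] | intermediate (not isolated)
16 | [2-hydroxy-4-(methoxymethoxy)phenyl](2-farnesyl-1,3-dithian-2-yl)methanone | CC(C)=CCC/C(C)=C/CC/C(C)=C/CC1(SCCCS1)C(=O)c1ccc(OCOC)cc1O | intermediate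
17 | (2,4-dihydroxyphenyl)(2-farnesyl-1,3-dithian-2-yl)methanone | CC(C)=CCC/C(C)=C/CC/C(C)=C/CC1(SCCCS1)C(=O)c1ccc(O)cc1O | intermediate
18 | (4E,8E)-1-(2,4-dihydroxyphenyl)-5,9,13-trimethyltetradeca-4,8,12-triene-1,2-dione (open diketone) | CC(C)=CCC/C(C)=C/CC/C(C)=C/CC(=O)C(=O)c1ccc(O)cc1O | intermediate (not isolated)
19 | racemic 2-farnesyl-2,6-dihydroxy-1-benzofuran-3(2H)-one | CC(C)=CCC/C(C)=C/CC/C(C)=C/CC1(O)Oc2cc(O)ccc2C1=O | intermediate
20 | quininium or quinidinium (2R)-2-farnesyl-2-hydroxy-3-oxo-2,3-dihydro-1-benzofuran-6-olate (alkaloid drawn without stereodescriptors throughout) | CC(C)=CCC/C(C)=C/CC/C(C)=C/C[C@@]1(O)Oc2cc([O-])ccc2C1=O.COc1ccc2nccc(C(O)C3CC4CC[NH+]3CC4C=C)c2c1 | intermediate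
21 | (2R)-2,6-dihydroxy-2-[(2E,6E)-3,7,11-trimethyldodeca-2,6,10-trien-1-yl]-1-benzofuran-3(2H)-one | CC(C)=CCC/C(C)=C/CC/C(C)=C/C[C@@]1(O)Oc2cc(O)ccc2C1=O | target

**Step count**

Total steps: 12. Longest linear sequence: 10 (steps 1–4, then 7–12, from hydroquinone); the acid branch (steps 5–6) joins at step 7.

**Steps most likely to fail**

1. Step 11 (proposed new method). The salt may oil out instead of crystallising because of the lipophilic chain, or prolonged contact with the amine may enolise the ring-opened diketone and move the first chain alkene into conjugation. Fallback: starting from racemate 19, the enantiomers are separated by preparative chromatography on a chiral stationary phase (amylose tris(3,5-dimethylphenylcarbamate), supercritical CO2/i-PrOH, column at or below 10 °C), which delivers target 21 directly. The unwanted (2S)-2-farnesyl-2,6-dihydroxy-1-benzofuran-3(2H)-one F1 is left to re-equilibrate to 19 in solution with a trace of Et3N and is recycled. The fallback comes back to the route at 21.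

2. Step 7. Bromide may be lost from the 2-bromoaryl anion before the acyl shift (giving a second aryne), the aryne may arylate a dithiane sulfur, the aryl anion may be protonated to the plain aryl ester, or the regioselectivity may be eroded. Fallback: starting from acid 11, amide coupling with MeNHOMe·HCl (EDC·HCl, i-Pr2NEt, CH2Cl2) gives N-methoxy-N-methyl-2-farnesyl-1,3-dithiane-2-carboxamide F2. Separately, commercial 4-bromoresorcinol is bis-protected (MOMCl, i-Pr2NEt) to 1-bromo-2,4-bis(methoxymethoxy)benzene F3, which on bromine–lithium exchange (n-BuLi, THF, −78 °C) gives [2,4-bis(methoxymethoxy)phenyl]lithium F4. Addition of this aryllithium to the Weinreb amide gives [2,4-bis(methoxymethoxy)phenyl](2-farnesyl-1,3-dithian-2-yl)methanone F5, and HCl in MeOH removes both MOM groups. The fallback comes back to the route at 17, so steps 7–9 are bypassed.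

3. Step 10. Hydrolysis of the 2-acyl dithiane may be sluggish or stall at an S,O-ketal, the acidic C6 phenol may be O-methylated, or acid may build up and attack the alkenes. Fallback: starting from 17, one sulfur is oxidised with NaIO4 (1.05 equiv, MeOH–H2O, 0 °C) to (2,4-dihydroxyphenyl)(2-farnesyl-1-oxido-1,3-dithian-2-yl)methanone F6 (diastereomer mixture). Dilute HCl in aqueous MeCN at room temperature then opens the sulfoxide (Pummerer-type C–S cleavage, the sulfur fragment leaving as a cyclic disulfide) and the phenol closes onto C2. The fallback comes back to the route at 19.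

**Further compounds**

F1 | step 11 | (2S)-2-farnesyl-2,6-dihydroxy-1-benzofuran-3(2H)-one | CC(C)=CCC/C(C)=C/CC/C(C)=C/C[C@]1(O)Oc2cc(O)ccc2C1=O
F2 | step 7 | N-methoxy-N-methyl-2-farnesyl-1,3-dithiane-2-carboxamide | CC(C)=CCC/C(C)=C/CC/C(C)=C/CC1(SCCCS1)C(=O)N(C)OC
F3 | step 7 | 1-bromo-2,4-bis(methoxymethoxy)benzene | COCOc1ccc(Br)c(OCOC)c1
F4 | step 7 | [2,4-bis(methoxymethoxy)phenyl]lithium | COCOc1ccc([Li])c(OCOC)c1
F5 | step 7 | [2,4-bis(methoxymethoxy)phenyl](2-farnesyl-1,3-dithian-2-yl)methanone | CC(C)=CCC/C(C)=C/CC/C(C)=C/CC1(SCCCS1)C(=O)c1ccc(OCOC)cc1OCOC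
F6 | step 10 | (2,4-dihydroxyphenyl)(2-farnesyl-1-oxido-1,3-dithian-2-yl)methanone | CC(C)=CCC/C(C)=C/CC/C(C)=C/CC1(SCCCS1=O)C(=O)c1ccc(O)cc1O
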